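**Plan**

- Retrosynthesis: the ring B quinone goes back to a benzyl-protected 2-hydroxy-3,4,5-trimethoxyphenyl group and ring C is opened at O1–C2. Ring A is cut at C5–C6, C4a–C8a and C8–C8a into a terminal alkyne, one CO ligand and a methoxy(1-methoxyvinyl)carbene of zerovalent chromium. The alkyne is cut at C3–C4 into an arylacetyl imide and propargyl bromide.
- Enabling feature: ring A is a 1,2,4-trioxygenated benzene in which C8a (bearing O1) is para to the C6 methoxy group and ortho to the C4a side chain. This is the 4-methoxyphenol pattern that a carbene–alkyne–CO benzannulation delivers.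
- Forward: ring B comes from 2,3,4-trimethoxyphenol and receives the C3 side chain; ring A is then built by the benzannulation, ring C is closed by Mitsunobu etherification, and ring B is oxidised to the quinone last.
- Stereochemistry: C3 is set once, by propargylating the (4S)-4-benzyloxazolidinone imide enolate on the face away from the auxiliary benzyl group. No later step touches it.

Key step: step 10

Remark: atoms are labelled on the isoflavan skeleton (O1, C2, C3, C4, C4a, C5 to C8, C8a; ring A benzo, ring C pyran, ring B quinone), and the target is taken as the (3S) isomer that its structure encodes.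

**Route**

Step 1
Reactants: 1 2,3,4-trimethoxyphenol
Product: 2 6-bromo-2,3,4-trimethoxyphenol
Conditions: NBS, i-Pr2NH (cat.), CH2Cl2, 0 °C
Reagents that add atoms: N-bromosuccinimide, O=C1CCC(=O)N1Br
Why: Amine-mediated electrophilic aromatic bromination of a para-blocked phenol, in which a hydrogen-bonded N-bromoamine should deliver bromine to the only free position ortho to the hydroxyl rather than to C5.

Step 2
Reactants: 2 6-bromo-2,3,4-trimethoxyphenol
Product: 3 2-(benzyloxy)-1-bromo-3,4,5-trimethoxybenzene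
Conditions: BnBr, K2CO3, DMF, rt
Reagents that add atoms: benzyl bromide, BrCc1ccccc1
Why: Williamson etherification of the phenoxide, giving a benzyl ether that can later be removed by hydrogenolysis to expose this one oxygen for the final oxidation.

Step 3
Reactants: 3 2-(benzyloxy)-1-bromo-3,4,5-trimethoxybenzene; 4 tert-butyl bromoacetate
Product: 6 tert-butyl [2-(benzyloxy)-3,4,5-trimethoxyphenyl]acetate, via Reformatsky reagent 5 (not isolated)
Conditions: 4, Zn dust, THF, rt; then 3, Pd(dba)2 (cat.), P(t-Bu)3 (cat.), THF, rt to 60 °C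
Reagents that add atoms: none
Why: Zinc insertion gives the Reformatsky reagent, and its palladium-catalysed α-arylation (a Negishi-type coupling under zerovalent palladium) is base-free and should stop cleanly at monoarylation with the ortho-alkoxy aryl bromide.

Step 4
Reactants: 6 tert-butyl [2-(benzyloxy)-3,4,5-trimethoxyphenyl]acetate
Product: 7 [2-(benzyloxy)-3,4,5-trimethoxyphenyl]acetic acid
Conditions: TFA, CH2Cl2, 0 °C to rt
Reagents that add atoms: none
Why: Acidolysis of the tert-butyl ester with loss of 2-methylpropene, under which aryl benzyl and aryl methyl ethers are stable at room temperature.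

Step 5
Reactants: 7 [2-(benzyloxy)-3,4,5-trimethoxyphenyl]acetic acid; 8 (4S)-4-benzyl-1,3-oxazolidin-2-one
Product: 10 (4S)-4-benzyl-3-{[2-(benzyloxy)-3,4,5-trimethoxyphenyl]acetyl}-1,3-oxazolidin-2-one, via mixed pivalic anhydride 9 (not isolated)
Conditions: PivCl, Et3N, THF, −20 °C; then LiCl, 8, rt
Reagents that add atoms: none
Why: Mixed-anhydride N-acylation of the oxazolidinone promoted by LiCl, in which the hindered pivaloyl carbonyl directs attack to the arylacetyl carbonyl.

Step 6
Reactants: 10 (4S)-4-benzyl-3-{[2-(benzyloxy)-3,4,5-trimethoxyphenyl]acetyl}-1,3-oxazolidin-2-one; 11 propargyl bromide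
Product: 13 (4S)-4-benzyl-3-{(2S)-2-[2-(benzyloxy)-3,4,5-trimethoxyphenyl]pent-4-ynoyl}-1,3-oxazolidin-2-one, via sodium enolate 12 (not isolated)
Conditions: NaN(SiMe3)2, THF, −78 °C; then 11, −78 to −40 °C
Reagents that add atoms: none
Why: Evans asymmetric alkylation, in which the chelated Z-enolate is attacked by propargyl bromide on the face opposite the C4 benzyl group of the auxiliary, setting the future C3 as (2S), with the minor diastereomer removable by chromatography.

Step 7
Reactants: 13 (4S)-4-benzyl-3-{(2S)-2-[2-(benzyloxy)-3,4,5-trimethoxyphenyl]pent-4-ynoyl}-1,3-oxazolidin-2-one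
Product: 14 (2S)-2-[2-(benzyloxy)-3,4,5-trimethoxyphenyl]pent-4-yn-1-ol
Conditions: LiBH4, MeOH (1 equiv), Et2O, 0 °C
Reagents that add atoms: none
Why: Reductive cleavage of the N-acyloxazolidinone by hydride attack at the exocyclic carbonyl, which at 0 °C should release the primary alcohol without epimerising the α-aryl centre and return the auxiliary.

Step 8
Reactants: 14 (2S)-2-[2-(benzyloxy)-3,4,5-trimethoxyphenyl]pent-4-yn-1-ol
Product: 15 (4S)-4-[2-(benzyloxy)-3,4,5-trimethoxyphenyl]-5-[(tert-butyldimethylsilyl)oxy]pent-1-yne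
Conditions: TBSCl, imidazole, CH2Cl2, rt
Reagents that add atoms: tert-butyldimethylsilyl chloride, CC(C)(C)[Si](C)(C)Cl
Why: Standard silylation of the primary alcohol, which masks the hydroxyl that could otherwise trap the ketene intermediate of the benzannulation.

Step 9
Reactants: 16 methyl vinyl ether; 17 chromium hexacarbonyl
Product: 20 pentacarbonyl[methoxy(1-methoxyethenyl)methylidene]chromium, via 1-methoxyvinyllithium 18 (not isolated), via lithium acylchromate 19 (not isolated)
Conditions: t-BuLi, THF, −78 to 0 °C; Cr(CO)6, THF, −78 °C to rt; then MeOTf, CH2Cl2, 0 °C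
Reagents that add atoms: methyl trifluoromethanesulfonate, COS(=O)(=O)C(F)(F)F
Why: Fischer carbene synthesis, in which the α-lithiated enol ether adds to a CO ligand of Cr(CO)6 and the resulting acylchromate is O-methylated by the hard methylating agent.

Step 10
Reactants: 15 (4S)-4-[2-(benzyloxy)-3,4,5-trimethoxyphenyl]-5-[(tert-butyldimethylsilyl)oxy]pent-1-yne; 20 pentacarbonyl[methoxy(1-methoxyethenyl)methylidene]chromium
Product: 22 2-{(2S)-2-[2-(benzyloxy)-3,4,5-trimethoxyphenyl]-3-[(tert-butyldimethylsilyl)oxy]propyl}-4,5-dimethoxyphenol, via tricarbonylchromium arene complex 21 (not isolated)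
Conditions: 20 (1.5 equiv), THF (0.05 M), 50 °C, Ar; then air, MeCN, rt
Reagents that add atoms: none
Why: Thermal loss of a cis CO from the zerovalent chromium carbene 20 lets the alkyne coordinate and insert into the Cr=C bond (C5–C6), a CO ligand then inserts to give a metal-bound dienylketene (C4a–C8a), and 6π electrocyclisation (C8–C8a) followed by tautomerisation gives the phenol as its Cr(CO)3 complex 21, from which air releases the arene. The closest known reaction type is the Dötz benzannulation of alkenyl(alkoxy)carbene chromium complexes with terminal alkynes, including α-oxygenated alkenyl complexes made from lithiated enol ethers. Ring A is the only ring closed, by disrotatory 6π electrocyclisation of the dienylketene, and no stereocentre is created. The step needs regioselective alkyne insertion; the steric difference between the hydrogen end and the branched alkyl end of 15 should place the substituted carbon next to the CO-derived carbon, so the new hydroxyl on C8a lies ortho to the chain and para to the C6 methoxy group. It also needs the ketene to cyclise rather than be trapped, which the silyl ether secures by removing the hydroxyl that could otherwise close a δ-lactone. The neutral, mildly warm conditions should leave the C3 centre, the benzyl ether and the silyl ether untouched.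

Step 11
Reactants: 22 2-{(2S)-2-[2-(benzyloxy)-3,4,5-trimethoxyphenyl]-3-[(tert-butyldimethylsilyl)oxy]propyl}-4,5-dimethoxyphenol
Product: 23 2-{(2S)-2-[2-(benzyloxy)-3,4,5-trimethoxyphenyl]-3-hydroxypropyl}-4,5-dimethoxyphenol
Conditions: Bu4NF, AcOH, THF, 0 °C to rt
Reagents that add atoms: none
Why: Fluoride-driven desilylation, buffered with acetic acid so that the electron-rich phenol is never held as an oxidation-prone phenoxide.

Step 12
Reactants: 23 2-{(2S)-2-[2-(benzyloxy)-3,4,5-trimethoxyphenyl]-3-hydroxypropyl}-4,5-dimethoxyphenol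
Product: 24 (3S)-3-[2-(benzyloxy)-3,4,5-trimethoxyphenyl]-6,7-dimethoxy-3,4-dihydro-2H-chromene
Conditions: PPh3, DIAD, THF (0.02 M), 0 °C to rt
Reagents that add atoms: none
Why: Intramolecular Mitsunobu etherification, in which the ring A phenol displaces the activated primary alcohol in a 6-exo-tet closure of O1–C2; C3 is not a reacting centre and keeps its configuration, and the benzyl ether on ring B rules out the competing five-membered closure.

Step 13
Reactants: 24 (3S)-3-[2-(benzyloxy)-3,4,5-trimethoxyphenyl]-6,7-dimethoxy-3,4-dihydro-2H-chromene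
Product: 25 6-[(3S)-6,7-dimethoxy-3,4-dihydro-2H-chromen-3-yl]-2,3,4-trimethoxyphenol
Conditions: H2 (1 atm), Pd/C, EtOAc, rt
Reagents that add atoms: none
Why: Hydrogenolysis of the benzyl aryl ether, with no other reducible group left in the molecule and the chroman C–O bonds not benzylic.

Step 14
Reactants: 25 6-[(3S)-6,7-dimethoxy-3,4-dihydro-2H-chromen-3-yl]-2,3,4-trimethoxyphenol
Product: 26 5-[(3S)-6,7-dimethoxy-3,4-dihydro-2H-chromen-3-yl]-2,3-dimethoxycyclohexa-2,5-diene-1,4-dione
Conditions: PhI(OAc)2, MeCN/H2O, 0 °C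
Reagents that add atoms: water, O
Why: Hypervalent-iodine oxidative demethylation of a para-methoxyphenol, in which water adds para to the activated phenol oxygen and methanol is lost to give the 1,4-quinone, while ring A has no free hydroxyl and should not be oxidised.

**Compound list**

1 | 2,3,4-trimethoxyphenol | COc1ccc(O)c(OC)c1OC | starting material
2 | 6-bromo-2,3,4-trimethoxyphenol | COc1cc(Br)c(O)c(OC)c1OC | intermediate
3 | 2-(benzyloxy)-1-bromo-3,4,5-trimethoxybenzene | COc1cc(Br)c(OCc2ccccc2)c(OC)c1OC | intermediate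
4 | tert-butyl bromoacetate | CC(C)(C)OC(=O)CBr | starting material
5 | (2-tert-butoxy-2-oxoethyl)zinc bromide (Reformatsky reagent) | CC(C)(C)OC(=O)C[Zn]Br | intermediate
6 | tert-butyl [2-(benzyloxy)-3,4,5-trimethoxyphenyl]acetate | CC(C)(C)OC(=O)Cc1cc(OC)c(OC)c(OC)c1OCc1ccccc1 | intermediate
7 | [2-(benzyloxy)-3,4,5-trimethoxyphenyl]acetic acid | OC(=O)Cc1cc(OC)c(OC)c(OC)c1OCc1ccccc1 | intermediate
8 | (4S)-4-benzyl-1,3-oxazolidin-2-one | O=C1OC[C@H](Cc2ccccc2)N1 | starting material
9 | [2-(benzyloxy)-3,4,5-trimethoxyphenyl]acetic pivalic anhydride | CC(C)(C)C(=O)OC(=O)Cc1cc(OC)c(OC)c(OC)c1OCc1ccccc1 | intermediate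
10 | (4S)-4-benzyl-3-{[2-(benzyloxy)-3,4,5-trimethoxyphenyl]acetyl}-1,3-oxazolidin-2-one | O=C(Cc1cc(OC)c(OC)c(OC)c1OCc1ccccc1)N1[C@@H](Cc2ccccc2)COC1=O | intermediate
11 | propargyl bromide (3-bromoprop-1-yne) | C#CCBr | starting material
12 | sodium (Z)-enolate of imide 10 | [Na+].[O-]/C(=C\c1cc(OC)c(OC)c(OC)c1OCc1ccccc1)N1[C@@H](Cc2ccccc2)COC1=O | intermediate
13 | (4S)-4-benzyl-3-{(2S)-2-[2-(benzyloxy)-3,4,5-trimethoxyphenyl]pent-4-ynoyl}-1,3-oxazolidin-2-one | C#CC[C@H](C(=O)N1[C@@H](Cc2ccccc2)COC1=O)c1cc(OC)c(OC)c(OC)c1OCc1ccccc1 | intermediate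
14 | (2S)-2-[2-(benzyloxy)-3,4,5-trimethoxyphenyl]pent-4-yn-1-ol | C#CC[C@H](CO)c1cc(OC)c(OC)c(OC)c1OCc1ccccc1 | intermediate
15 | (4S)-4-[2-(benzyloxy)-3,4,5-trimethoxyphenyl]-5-[(tert-butyldimethylsilyl)oxy]pent-1-yne | C#CC[C@H](CO[Si](C)(C)C(C)(C)C)c1cc(OC)c(OC)c(OC)c1OCc1ccccc1 | intermediate
16 | methyl vinyl ether | C=COC | starting material
17 | chromium hexacarbonyl | O=C=[Cr](=C=O)(=C=O)(=C=O)(=C=O)=C=O | starting material
18 | 1-methoxyvinyllithium | [Li]C(=C)OC | intermediate
19 | lithium pentacarbonyl(2-methoxyacryloyl)chromate | [Li+].C=C(OC)C([O-])=[Cr](=C=O)(=C=O)(=C=O)(=C=O)=C=O | intermediate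
20 | pentacarbonyl[methoxy(1-methoxyethenyl)methylidene]chromium | C=C(OC)C(OC)=[Cr](=C=O)(=C=O)(=C=O)(=C=O)=C=O | intermediate
21 | tricarbonylchromium complex of 22, bound η6 to ring A (the η6 bond is written as a dot) | COc1cc(O)c(C[C@H](CO[Si](C)(C)C(C)(C)C)c2cc(OC)c(OC)c(OC)c2OCc2ccccc2)cc1OC.O=C=[Cr](=C=O)=C=O | intermediate
22 | 2-{(2S)-2-[2-(benzyloxy)-3,4,5-trimethoxyphenyl]-3-[(tert-butyldimethylsilyl)oxy]propyl}-4,5-dimethoxyphenol | COc1cc(O)c(C[C@H](CO[Si](C)(C)C(C)(C)C)c2cc(OC)c(OC)c(OC)c2OCc2ccccc2)cc1OC | intermediate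
23 | 2-{(2S)-2-[2-(benzyloxy)-3,4,5-trimethoxyphenyl]-3-hydroxypropyl}-4,5-dimethoxyphenol | COc1cc(O)c(C[C@H](CO)c2cc(OC)c(OC)c(OC)c2OCc2ccccc2)cc1OC | intermediate
24 | (3S)-3-[2-(benzyloxy)-3,4,5-trimethoxyphenyl]-6,7-dimethoxy-3,4-dihydro-2H-chromene | COc1cc([C@H]2COc3cc(OC)c(OC)cc3C2)c(OCc4ccccc4)c(OC)c1OC | intermediate
25 | 6-[(3S)-6,7-dimethoxy-3,4-dihydro-2H-chromen-3-yl]-2,3,4-trimethoxyphenol | COc1cc([C@H]2COc3cc(OC)c(OC)cc3C2)c(O)c(OC)c1OC | intermediate
26 | 5-[(3S)-6,7-dimethoxy-3,4-dihydro-2H-chromen-3-yl]-2,3-dimethoxycyclohexa-2,5-diene-1,4-dione | COC1=C(OC)C(=O)C([C@H]2COc3cc(OC)c(OC)cc3C2)=CC1=O | target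

**Step count**

Total: 14 steps. Longest linear sequence: 13 steps (steps 1 to 8, then 10 to 14); step 9 is a one-step branch.

**Steps most likely to fail, with fallbacks**

Step 10 (this fallback also covers a failure to prepare or handle carbene 20 in step 9). The electron-rich carbene may decompose before the alkyne inserts, the ketene intermediate may be diverted into cyclobutenone or furan formation, or the electron-rich phenol may be over-oxidised during air demetallation. The fallback gives up the benzannulation and brings ring A in as a ready-made benzyl electrophile; it sets out from imide 10 and returns at 23. Commercial 2-hydroxy-4,5-dimethoxybenzaldehyde (COc1cc(O)c(C=O)cc1OC) is protected with MOMCl and i-Pr2NEt to give 4,5-dimethoxy-2-(methoxymethoxy)benzaldehyde F1. Reduction with NaBH4 gives [4,5-dimethoxy-2-(methoxymethoxy)phenyl]methanol F2, and Appel bromination (CBr4, PPh3) gives 1-(bromomethyl)-4,5-dimethoxy-2-(methoxymethoxy)benzene F3, which is used at once. The sodium enolate 12 of imide 10 is alkylated with F3 under the conditions of step 6, on the same face, to give (4S)-4-benzyl-3-{(2S)-2-[2-(benzyloxy)-3,4,5-trimethoxyphenyl]-3-[4,5-dimethoxy-2-(methoxymethoxy)phenyl]propanoyl}-1,3-oxazolidin-2-one F4. LiBH4 cleavage as in step 7 gives (2S)-2-[2-(benzyloxy)-3,4,5-trimethoxyphenyl]-3-[4,5-dimethoxy-2-(methoxymethoxy)phenyl]propan-1-ol F5, and HCl in MeOH removes the MOM group to give 23, which enters step 12.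

Step 1. Bromination may occur at C5, which is activated by the neighbouring methoxy groups, or may run on to the dibromide. The fallback fixes the position by a sigmatropic shift that can only reach the single free ortho carbon; it sets out from 1 and returns at acid 7. Allylation of 1 (allyl bromide, K2CO3, acetone) gives 1,2,3-trimethoxy-4-(prop-2-en-1-yloxy)benzene F6. Claisen rearrangement (N,N-diethylaniline, 200 °C) gives 2,3,4-trimethoxy-6-(prop-2-en-1-yl)phenol F7, and benzylation (BnBr, K2CO3) gives 2-(benzyloxy)-3,4,5-trimethoxy-1-(prop-2-en-1-yl)benzene F8. Lemieux–Johnson cleavage (OsO4 cat., NaIO4, 2,6-lutidine, dioxane/H2O) gives [2-(benzyloxy)-3,4,5-trimethoxyphenyl]acetaldehyde F9, and Pinnick oxidation (NaClO2, NaH2PO4, 2-methylbut-2-ene) gives 7, which enters step 5.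

Step 6. Facial selectivity may be incomplete, the acidic α-aryl centre may epimerise during alkylation or quench, or propargyl bromide may react sluggishly or through its allenyl mode. The fallback sets C3 by catalytic asymmetric conjugate addition instead; it sets out from bromide 3 and returns at alcohol 14. Bromine–lithium exchange (n-BuLi, THF, −78 °C), B(OMe)3 and acidic work-up give [2-(benzyloxy)-3,4,5-trimethoxyphenyl]boronic acid F10. Hayashi–Miyaura addition to furan-2(5H)-one with Rh(acac)(C2H4)2 and the BINAP enantiomer that the facial model for cyclic acceptors assigns to this product (expected to be (S)-BINAP) in dioxane/H2O should give (4S)-4-[2-(benzyloxy)-3,4,5-trimethoxyphenyl]oxolan-2-one F11. Reduction with i-Bu2AlH (CH2Cl2, −78 °C) gives (4S)-4-[2-(benzyloxy)-3,4,5-trimethoxyphenyl]oxolan-2-ol F12, and Ohira–Bestmann homologation (dimethyl (1-diazo-2-oxopropyl)phosphonate, K2CO3, MeOH) converts the lactol into 14, which enters step 8.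

**Further compounds**

F1 | step 10 | 4,5-dimethoxy-2-(methoxymethoxy)benzaldehyde | COCOc1cc(OC)c(OC)cc1C=O
F2 | step 10 | [4,5-dimethoxy-2-(methoxymethoxy)phenyl]methanol | COCOc1cc(OC)c(OC)cc1CO
F3 | step 10 | 1-(bromomethyl)-4,5-dimethoxy-2-(methoxymethoxy)benzene | COCOc1cc(OC)c(OC)cc1CBr
F4 | step 10 | (4S)-4-benzyl-3-{(2S)-2-[2-(benzyloxy)-3,4,5-trimethoxyphenyl]-3-[4,5-dimethoxy-2-(methoxymethoxy)phenyl]propanoyl}-1,3-oxazolidin-2-one | COCOc1cc(OC)c(OC)cc1C[C@H](C(=O)N1[C@@H](Cc2ccccc2)COC1=O)c1cc(OC)c(OC)c(OC)c1OCc1ccccc1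
F5 | step 10 | (2S)-2-[2-(benzyloxy)-3,4,5-trimethoxyphenyl]-3-[4,5-dimethoxy-2-(methoxymethoxy)phenyl]propan-1-ol | COCOc1cc(OC)c(OC)cc1C[C@H](CO)c1cc(OC)c(OC)c(OC)c1OCc1ccccc1
F6 | step 1 | 1,2,3-trimethoxy-4-(prop-2-en-1-yloxy)benzene | C=CCOc1ccc(OC)c(OC)c1OC
F7 | step 1 | 2,3,4-trimethoxy-6-(prop-2-en-1-yl)phenol | C=CCc1cc(OC)c(OC)c(OC)c1O
F8 | step 1 | 2-(benzyloxy)-3,4,5-trimethoxy-1-(prop-2-en-1-yl)benzene | C=CCc1cc(OC)c(OC)c(OC)c1OCc1ccccc1
F9 | step 1 | [2-(benzyloxy)-3,4,5-trimethoxyphenyl]acetaldehyde | O=CCc1cc(OC)c(OC)c(OC)c1OCc1ccccc1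
F10 | step 6 | [2-(benzyloxy)-3,4,5-trimethoxyphenyl]boronic acid | OB(O)c1cc(OC)c(OC)c(OC)c1OCc1ccccc1
F11 | step 6 | (4S)-4-[2-(benzyloxy)-3,4,5-trimethoxyphenyl]oxolan-2-one | O=C1C[C@@H](c2cc(OC)c(OC)c(OC)c2OCc2ccccc2)CO1
F12 | step 6 | (4S)-4-[2-(benzyloxy)-3,4,5-trimethoxyphenyl]oxolan-2-ol | OC1C[C@@H](c2cc(OC)c(OC)c(OC)c2OCc2ccccc2)CO1
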